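**Retrosynthetic overview**

1. Epoxytwinol A (28) is traced back to an arene-level cage. Each cyclohexenone ring (C4a–C5–C6–C7–C8–C8a) is unmasked last from a C8 phenol: dearomatisation to the C8-keto/C5-ketal dienone, C6–C7 epoxidation, C8 reduction, ketal hydrolysis.
2. Feature: in that cage each benzo ring is fused at C4a/C8a to a pyran whose atoms C1–O2–C3(CH3)–C4 tether the two fusion carbons. This is the retron of a 1,7-diyne + acetylene [2+2+2], with C6/C7 from acetylene. The tether atoms of both halves, joined C1–C1' and C4–C4', form a 1,4-dioxocane with O2/O2'.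
3. Key disconnection: double transannular [2+2+2] of tetraalkynyl dioxocane 18 with two acetylenes. Ring order: pyran + benzene of one half, then pyran + benzene of the other, which also completes the central eight-membered carbocycle.
4. Boron sits only on the C1/C1' arms (giving C8/C8'–OH) and SiMe3 on the C4/C4' arms (giving C5/C5'–H, oxidised later to the ketal). With four identical boronates the two carbonyls of each ring could not be told apart in the final reduction.
5. The dioxocane is formed first, by double Nicholas etherification of diyne-diol 8 (C3–C4–C4'–C3', from oxidative coupling of two molecules of methyl (R)-3-hydroxybutanoate) with the Co2(CO)6-complexed glyoxal/ethyne adduct 13 (C1–C1').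

Key step: step 10

Locants: each half of the cage is numbered like an isochroman (C1 = O–CH, O2, C3 = CH–CH3, C4, C4a, C5–C8, C8a); the second half is primed; the halves are joined C1–C1' and C4–C4'. Dioxocane atoms O1/C2/C3/O4/C5/C6/C7/C8 correspond to O2/C1/C1'/O2'/C3'/C4'/C4/C3.
Remark: glyoxal is used as the anhydrous monomer generated from its commercial trimer dihydrate, and diacetate 12 is carried as the dl/meso mixture because both of its carbinol centres are ionised and re-set in step 7.

**Route**

Step 1
Reactants: 1 methyl (R)-3-hydroxybutanoate (2 molecules incorporated)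
Product: 4 (1R,4R,5R,8R)-4,8-dimethyl-3,7-dioxabicyclo[3.3.0]octane-2,6-dione, via dilithium alkoxide enolate 2 (not isolated), via hydroxy diester 3 (not isolated)
Conditions: LiN(i-Pr)2 (2.2 equiv per 1), THF, −78 to −30 °C; CuBr2 (1.0 equiv per 1), −78 °C to rt; aq. HCl; then TsOH (cat.), toluene, 80 °C
Reagents that add atoms: none
Why: Oxidative enolate homocoupling by divalent copper (one-electron oxidation of the Fráter–Seebach alkoxide enolate to the α-ester radical and C–C coupling) should join two molecules of 1 at C2 with each new bond anti to the C3 methyl of the chelate, which sets both new centres R, and because only like-configured diesters can close with loss of two molecules of methanol to a cis-fused bis-γ-lactone the lactonisation lets 4 (both methyl groups endo) be separated from the other diastereomers by crystallisation or chromatography.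

Step 2
Reactants: 4 bis-γ-lactone
Product: 5 (1R,4R,5R,8R)-4,8-dimethyl-3,7-dioxabicyclo[3.3.0]octane-2,6-diol (bis-lactol, anomer mixture)
Conditions: i-Bu2AlH (2.3 equiv), CH2Cl2, −78 °C; aq. potassium sodium tartrate
Reagents that add atoms: none
Why: Partial reduction of a γ-lactone to the lactol with i-Bu2AlH works because the tetrahedral aluminium alkoxide persists at −78 °C until work-up; the four ring stereocentres are untouched and the two new anomeric centres are of no consequence.

Step 3
Reactants: 5 bis-lactol
Product: 6 (2R,3S,4S,5R)-3,4-diethynylhexane-2,5-diol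
Conditions: dimethyl (1-diazo-2-oxopropyl)phosphonate (3 equiv), K2CO3 (4 equiv), MeOH, 0 °C to rt
Reagents that add atoms: dimethyl (1-diazo-2-oxopropyl)phosphonate, CC(=O)C(=[N+]=[N-])P(=O)(OC)OC
Why: Seyferth–Gilbert homologation with the Ohira–Bestmann reagent converts the small equilibrium amount of hydroxy aldehyde of each lactol into a terminal alkyne and frees the C3/C3' hydroxyls in the same operation, and the low stationary concentration of free aldehyde should limit base-induced epimerisation at C4/C4'.

Step 4
Reactants: 6 diyne-diol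
Product: 8 (2R,3S,4S,5R)-3,4-bis[(trimethylsilyl)ethynyl]hexane-2,5-diol, via tetrasilylated diol 7 (not isolated)
Conditions: n-BuLi (4.2 equiv), THF, −78 °C; Me3SiCl (4.5 equiv), −78 °C to rt; then citric acid, MeOH, rt
Reagents that add atoms: chlorotrimethylsilane, C[Si](C)(C)Cl
Why: Exhaustive lithiation (two alkoxides and two acetylides) followed by silylation and selective acid methanolysis of the labile O–SiMe3 groups is the standard C-silylation of terminal alkynes in alkynols and touches no stereocentre.

Step 5
Reactants: 9 glyoxal; 10 ethynylmagnesium bromide (2.4 equiv)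
Product: 12 hexa-1,5-diyne-3,4-diyl diacetate (dl/meso mixture), via magnesium dialkoxide 11 (not isolated)
Conditions: THF, −30 °C to rt; then Ac2O (3 equiv), 0 °C to rt
Reagents that add atoms: acetic anhydride, CC(=O)OC(C)=O
Why: Twofold 1,2-addition of an alkynyl Grignard reagent to the dialdehyde followed by acylation of the magnesium alkoxides in the same flask should give the bis-propargylic diacetate, whose dl/meso composition is irrelevant because both centres are ionised in step 7.

Step 6
Reactants: 12 diacetate
Product: 13 bis[hexacarbonyldicobalt] complex of 12 (each C≡C bridging a Co2(CO)6 unit)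
Conditions: Co2(CO)8 (2.1 equiv), CH2Cl2, rt
Reagents that add atoms: octacarbonyldicobalt, O=C=[Co](=C=O)(=C=O)(=C=O)[Co](=C=O)(=C=O)(=C=O)=C=O
Why: Terminal alkynes displace two CO ligands of Co2(CO)8 at room temperature to give the alkyne-bridged Co2(CO)6 clusters that stabilise propargylic cations (Nicholas complexes), with no stereochemical consequence.

Step 7
Reactants: 13 bis-cluster diacetate; 8 bis(silylalkynyl) diol (1.0 equiv)
Product: 15 bis[hexacarbonyldicobalt] complex of dioxocane 16 (clusters on the two alkynes at C2/C3 of the dioxocane), via open-chain mono-ether 14 (not isolated)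
Conditions: BF3·OEt2 (3 equiv), 4 Å MS, CH2Cl2 (0.003 M), slow addition of 8, −20 to 0 °C, then 0 °C until the isomer composition no longer changes
Reagents that add atoms: none
Why: Double Nicholas etherification, in which BF3 ionises each propargylic acetate to a cobalt-stabilised cation that is trapped first inter- and then intramolecularly by the two hydroxyls of 8, should close the 1,4-dioxocane, and since ether formation is reversible under these conditions C1 and C1' are expected to equilibrate to the isomer in which each cluster-bearing carbon is cis to the methyl group across its ring oxygen and the two bulky clusters are trans, which is the (R,R) arrangement needed.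

Step 8
Reactants: 15 bis-cluster dioxocane
Product: 16 (2S,3S,5R,6S,7S,8R)-2,3-diethynyl-5,8-dimethyl-6,7-bis[(trimethylsilyl)ethynyl]-1,4-dioxocane
Conditions: (NH4)2Ce(NO3)6 (excess), acetone, −78 to 0 °C
Reagents that add atoms: none
Why: Oxidative decomplexation of alkyne–Co2(CO)6 clusters by tetravalent cerium is the standard release of the free alkyne after a Nicholas reaction and leaves ethers, silylalkynes and all stereocentres intact.

Step 9
Reactants: 16 dioxocane
Product: 18 (2S,3S,5R,6S,7S,8R)-5,8-dimethyl-2,3-bis[(4,4,5,5-tetramethyl-1,3,2-dioxaborolan-2-yl)ethynyl]-6,7-bis[(trimethylsilyl)ethynyl]-1,4-dioxocane, via dilithium bis(acetylide) 17 (not isolated)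
Conditions: n-BuLi (2.05 equiv), THF, −78 °C; 2-isopropoxy-4,4,5,5-tetramethyl-1,3,2-dioxaborolane (2.2 equiv); HCl in Et2O (2.1 equiv), −78 °C to rt; used crude
Reagents that add atoms: 2-isopropoxy-4,4,5,5-tetramethyl-1,3,2-dioxaborolane, CC(C)OB1OC(C)(C)C(C)(C)O1
Why: Lithiation of the two terminal alkynes (the silyl-capped arms are inert), borylation of the acetylides with the isopropoxyborolane and collapse of the ate complexes with anhydrous HCl is the standard preparation of alkynyl pinacol boronates and touches no stereocentre.

Step 10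
Reactants: 18 tetraalkynyl dioxocane; 19 acetylene (2 molecules incorporated)
Product: 21 (1S,3R,4S,1'S,3'R,4'S)-configured dibenzo cage (two 3-methylisochroman units joined C1–C1' and C4–C4') carrying Bpin at C8/C8' and SiMe3 at C5/C5', via mono-annulated arene 20 (not isolated)
Conditions: acetylene (1 atm, slow stream), CpCo(CO)2 (2 × 20 mol %), degassed toluene (0.005 M), 110 °C, hν (visible lamp)
Reagents that add atoms: none
Why: Proposed new method: photolytic loss of CO from CpCo(CO)2 gives a CpCo fragment that should couple the C1 and C4 alkynyl arms, held cis-1,4 across O2–C3 of the dioxocane as a 1,7-diyne, oxidatively to a cobaltacyclopentadiene carrying Bpin and SiMe3 on the carbons next to cobalt, after which acetylene inserts and reductive elimination releases the arene and the catalyst, and the same sequence then repeats on the C1'/C4' pair. The closest known reactions are CpCo- and Rh-catalysed [2+2+2] cocyclisations of open-chain ether-tethered 1,7-diynes, including silyl- and boryl-capped ones, with alkynes to give isochromans, which have not been run transannularly on a medium ring or twice in one substrate. Each pyran ring closes by C4a–C8a bond formation in the oxidative cyclometalation (six-membered ring from the 1,7-diyne) and each benzene ring closes by the two bonds to acetylene (C5–C6 and C7–C8) through alkyne insertion and reductive elimination. No stereocentre is formed, and C1, C3 and C4 of both halves are carried through because the metal never touches them. The step needs pairing selectivity (C1 with C4 and C1' with C4', not the vicinal or trans-disposed arms) and cross-selectivity over acetylene homotrimerisation: only the cis-1,4 pairs can form an unstrained six-membered metallabicycle, the vicinal pairs would need a cyclobutane-fused metallacycle, and the bulky Bpin and SiMe3 caps keep the arms from entering as the third alkyne. The gain of two benzene rings should pay for the strain of the bridged cage.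

Step 11
Reactants: 21 dibenzo cage
Product: 22 cage bis-phenol with OH at C8/C8' and SiMe3 at C5/C5'
Conditions: H2O2 (30% aq), NaOH (aq), THF, 0 °C
Reagents that add atoms: hydrogen peroxide, OO
Why: Oxidation of aryl pinacol boronates with alkaline hydrogen peroxide (1,2-aryl shift from boron to oxygen in the peroxo ate complex) should give the C8/C8' phenols while the aryl silanes and all stereocentres remain unchanged.

Step 12
Reactants: 22 silylated bis-phenol
Product: 23 cage bis-phenol with OH at C8/C8' and H at C5/C5'
Conditions: CF3CO2H (5 equiv), CH2Cl2, 0 °C, short reaction time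
Reagents that add atoms: none
Why: Acid-mediated ipso-protodesilylation is fast for an aryl silane para to a hydroxyl group (protonation at the silicon-bearing carbon gives a β-silyl-stabilised arenium ion that loses the silyl group), so C5/C5' should be freed as C–H under conditions mild enough for the benzylic ethers.

Step 13
Reactants: 23 bis-phenol
Product: 25 cage bis(quinone monoketal) with C8/C8' ketones and C5/C5' dimethyl ketals, via bis(4-methoxyphenol) 24 (not isolated)
Conditions: PhI(OAc)2 (4.4 equiv), MeOH, 0 °C to rt
Reagents that add atoms: methanol, CO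
Why: Hypervalent-iodine oxidative dearomatisation of a para-unsubstituted phenol in methanol, in which the first equivalent of PhI(OAc)2 introduces methoxide para to the hydroxyl and the second converts the resulting 4-methoxyphenol into the 4,4-dimethoxycyclohexa-2,5-dienone, should place the carbonyl at C8/C8' and the ketal at C5/C5' without creating a stereocentre.

Step 14
Reactants: 25 bis(quinone monoketal)
Product: 26 bis(epoxy ketone) with (6R,7S,6'R,7'S) epoxides on the convex faces
Conditions: t-BuOOH (anhydrous, in decane), DBU, CH2Cl2, 0 °C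
Reagents that add atoms: tert-butyl hydroperoxide, CC(C)(C)OO
Why: Weitz–Scheffer nucleophilic epoxidation should occur only at the disubstituted C6=C7 enone double bond (the tetrasubstituted C4a=C8a bond is inert), with peroxide attack at C6 from the convex face of the V-shaped cage, anti to the C1–C1' and C4–C4' bonds that hold the other half, which sets C6/C7 and C6'/C7' as in the target.

Step 15
Reactants: 26 bis(epoxy ketone)
Product: 27 bis(epoxy alcohol) bis-ketal, (6R,7R,8S,6'R,7'R,8'S), each hydroxyl anti to its epoxide
Conditions: i-Bu2AlH (2.5 equiv), THF, −78 °C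
Reagents that add atoms: none
Why: 1,2-Reduction of the epoxy enone by i-Bu2AlH is expected to deliver hydride to C8 from the convex face, both because aluminium coordinates the epoxide oxygen on that face and because the concave face is blocked by the C1 substituent, so that each new hydroxyl is anti to its epoxide as in the target while the ketal protects C5.

Step 16
Reactants: 27 bis-ketal
Product: 28 epoxytwinol A
Conditions: montmorillonite K10, wet CH2Cl2, rt
Reagents that add atoms: water, O
Why: Mild acid-catalysed hydrolysis of the allylic dimethyl ketals on acidic clay should unmask the C5/C5' enone carbonyls without opening the epoxides or ionising the allylic alcohols, and no stereocentre is affected.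

**Compound list**

1 | methyl (R)-3-hydroxybutanoate | C[C@@H](O)CC(=O)OC | starting material
2 | dilithium alkoxide enolate of 1 (not isolated) | C[C@@H]([O-])C=C([O-])OC.[Li+].[Li+] | intermediate
3 | dimethyl (2R,3R)-2,3-bis[(1R)-1-hydroxyethyl]butanedioate (not isolated) | C[C@@H](O)[C@H](C(=O)OC)[C@@H](C(=O)OC)[C@@H](C)O | intermediate
4 | (1R,4R,5R,8R)-4,8-dimethyl-3,7-dioxabicyclo[3.3.0]octane-2,6-dione (cis-fused bis-γ-lactone, methyls endo) | C[C@H]1OC(=O)[C@@H]2[C@H]1C(=O)O[C@@H]2C | intermediate
5 | (1R,4R,5R,8R)-4,8-dimethyl-3,7-dioxabicyclo[3.3.0]octane-2,6-diol (anomer mixture) | C[C@H]1OC(O)[C@@H]2[C@H]1C(O)O[C@@H]2C | intermediate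
6 | (2R,3S,4S,5R)-3,4-diethynylhexane-2,5-diol | C[C@@H](O)[C@H](C#C)[C@@H](C#C)[C@@H](C)O | intermediate
7 | (2R,3S,4S,5R)-2,5-bis(trimethylsilyloxy)-3,4-bis[(trimethylsilyl)ethynyl]hexane (not isolated) | C[C@@H](O[Si](C)(C)C)[C@H](C#C[Si](C)(C)C)[C@@H](C#C[Si](C)(C)C)[C@@H](C)O[Si](C)(C)C | intermediate
8 | (2R,3S,4S,5R)-3,4-bis[(trimethylsilyl)ethynyl]hexane-2,5-diol | C[C@@H](O)[C@H](C#C[Si](C)(C)C)[C@@H](C#C[Si](C)(C)C)[C@@H](C)O | intermediate
9 | glyoxal | O=CC=O | starting material
10 | ethynylmagnesium bromide | C#C[Mg]Br | starting material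
11 | bis(bromomagnesium) hexa-1,5-diyne-3,4-diolate (not isolated) | C#CC(O[Mg]Br)C(O[Mg]Br)C#C | intermediate
12 | hexa-1,5-diyne-3,4-diyl diacetate (dl/meso mixture) | CC(=O)OC(C#C)C(C#C)OC(C)=O | intermediate
13 | bis[hexacarbonyldicobalt] complex of 12 | CC(=O)OC(C12[Co]3(=C=O)(=C=O)(=C=O)[Co]1(=C=O)(=C=O)(=C=O)[CH]23)C(OC(C)=O)C12[Co]3(=C=O)(=C=O)(=C=O)[Co]1(=C=O)(=C=O)(=C=O)[CH]23 | intermediate
14 | open-chain mono-ether of 8 with the bis-cluster, one acetate left (not isolated; propargylic centres not yet fixed) | C[C@@H](O)[C@H](C#C[Si](C)(C)C)[C@@H](C#C[Si](C)(C)C)[C@@H](C)OC(C12[Co]3(=C=O)(=C=O)(=C=O)[Co]1(=C=O)(=C=O)(=C=O)[CH]23)C(OC(C)=O)C12[Co]3(=C=O)(=C=O)(=C=O)[Co]1(=C=O)(=C=O)(=C=O)[CH]23 | intermediate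
15 | bis[hexacarbonyldicobalt] complex of dioxocane 16 | C[C@H]1O[C@@H](C23[Co]4(=C=O)(=C=O)(=C=O)[Co]2(=C=O)(=C=O)(=C=O)[CH]34)[C@H](C23[Co]4(=C=O)(=C=O)(=C=O)[Co]2(=C=O)(=C=O)(=C=O)[CH]34)O[C@H](C)[C@H](C#C[Si](C)(C)C)[C@H]1C#C[Si](C)(C)C | intermediate
16 | (2S,3S,5R,6S,7S,8R)-2,3-diethynyl-5,8-dimethyl-6,7-bis[(trimethylsilyl)ethynyl]-1,4-dioxocane | C[C@H]1O[C@@H](C#C)[C@H](C#C)O[C@H](C)[C@H](C#C[Si](C)(C)C)[C@H]1C#C[Si](C)(C)C | intermediate
17 | dilithium bis(acetylide) of 16 (not isolated) | C[C@H]1O[C@@H](C#C[Li])[C@H](C#C[Li])O[C@H](C)[C@H](C#C[Si](C)(C)C)[C@H]1C#C[Si](C)(C)C | intermediate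
18 | (2S,3S,5R,6S,7S,8R)-5,8-dimethyl-2,3-bis[(pinacolboryl)ethynyl]-6,7-bis[(trimethylsilyl)ethynyl]-1,4-dioxocane (key-step precursor) | C[C@H]1O[C@@H](C#CB2OC(C)(C)C(C)(C)O2)[C@H](C#CB2OC(C)(C)C(C)(C)O2)O[C@H](C)[C@H](C#C[Si](C)(C)C)[C@H]1C#C[Si](C)(C)C | intermediate
19 | acetylene | C#C | starting material
20 | mono-annulated arene: one isochroman fused on the dioxocane, C1'/C4' arms intact (not isolated) | C[C@H]1O[C@H]2c3c(c([Si](C)(C)C)ccc3B4OC(C)(C)C(C)(C)O4)[C@@H]1[C@@H](C#C[Si](C)(C)C)[C@@H](C)O[C@H]2C#CB3OC(C)(C)C(C)(C)O3 | intermediate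
21 | (1S,3R,4S,1'S,3'R,4'S) dibenzo cage, Bpin at C8/C8', SiMe3 at C5/C5' (key-step product) | C[C@H]1O[C@H]2c3c(c([Si](C)(C)C)ccc3B4OC(C)(C)C(C)(C)O4)[C@@H]1[C@H]1c3c(c(B4OC(C)(C)C(C)(C)O4)ccc3[Si](C)(C)C)[C@@H]2O[C@@H]1C | intermediate
22 | cage bis-phenol, OH at C8/C8', SiMe3 at C5/C5' | C[C@H]1O[C@H]2c3c(c([Si](C)(C)C)ccc3O)[C@@H]1[C@H]1c3c(c(O)ccc3[Si](C)(C)C)[C@@H]2O[C@@H]1C | intermediate
23 | cage bis-phenol, OH at C8/C8', H at C5/C5' | C[C@H]1O[C@H]2c3c(cccc3O)[C@@H]1[C@H]1c3c(c(O)ccc3)[C@@H]2O[C@@H]1C | intermediate
24 | cage bis(4-methoxyphenol), OH at C8/C8', OMe at C5/C5' (not isolated) | C[C@H]1O[C@H]2c3c(c(OC)ccc3O)[C@@H]1[C@H]1c3c(c(O)ccc3OC)[C@@H]2O[C@@H]1C | intermediate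
25 | cage bis(quinone monoketal), C8/C8' ketone, C5/C5' dimethyl ketal | C[C@H]1O[C@H]2C3=C(C(OC)(OC)C=CC3=O)[C@@H]1[C@H]1C3=C(C(=O)C=CC3(OC)OC)[C@@H]2O[C@@H]1C | intermediate
26 | bis(epoxy ketone), (6R,7S,6'R,7'S), epoxides on the convex faces | C[C@H]1O[C@H]2C3=C(C(OC)(OC)[C@@H]4O[C@@H]4C3=O)[C@@H]1[C@H]1C3=C(C(=O)[C@H]4O[C@H]4C3(OC)OC)[C@@H]2O[C@@H]1C | intermediate
27 | bis(epoxy alcohol) bis-ketal, (6R,7R,8S,6'R,7'R,8'S) | C[C@H]1O[C@H]2C3=C(C(OC)(OC)[C@@H]4O[C@@H]4[C@H]3O)[C@@H]1[C@H]1C3=C([C@H](O)[C@H]4O[C@H]4C3(OC)OC)[C@@H]2O[C@@H]1C | intermediate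
28 | epoxytwinol A | C[C@H]1O[C@H]2C3=C(C(=O)[C@@H]4O[C@@H]4[C@H]3O)[C@@H]1[C@H]1C3=C([C@H](O)[C@H]4O[C@H]4C3=O)[C@@H]2O[C@@H]1C | target

**Step count**

Total: 16 steps. Longest linear sequence: 14 steps (steps 1–4 and 7–16); steps 5–6 make the second fragment.

**Steps most likely to fail**

1. Step 10 (Proposed new method). What may go wrong: the cobalt centre may fail to bring the two cis-1,4 alkynyl arms together across the medium ring, so that the arms react one by one with acetylene or the sequence stops after the first annulation. Acetylene self-trimerisation may also outrun the cocyclisation. Fallback, stoichiometric and stepwise with known reaction types: it sets out from 18. The transannular C–C bonds are made first with a divalent titanium alkoxide reagent, Ti(O-i-Pr)4/2 i-PrMgCl in Et2O at −50 °C, which cyclises silyl- and heteroatom-capped diynes to titanacyclopentadienes. This should give the bis(titanacyclopentadiene) F1 (not isolated; an aliquot can be checked by deuterolysis). Ethynyl p-tolyl sulfone is then added as an acetylene surrogate: it inserts and loses sulfinate, which aromatises each ring to the bis(aryltitanium) sulfinate F2 (not isolated; titanium is drawn at C6/C6', and its position is erased in the next operation). Protonolysis with aq. HCl comes back to the route at 21.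

2. Step 7. What may go wrong: intermolecular etherification may outpace closure of the eight-membered ring and give oligomers; the cobalt-stabilised cations may eliminate to enynes; equilibration at C1/C1' may end at a diastereomer other than the cis-across-oxygen one. Fallback: cobalt is left out and the two propargylic C–O bonds are made by copper-catalysed asymmetric propargylic etherification. A chiral monovalent copper–pybox catalyst turns terminal propargylic esters into copper allenylidenes that are attacked by alcohols, so the configuration is set by the catalyst under kinetic control. It sets out from 12 and 8. With [Cu(MeCN)4]BF4, the Ph-pybox enantiomer that delivers the (S)-ether, i-Pr2NEt, CH2Cl2, −20 °C and 1:1 stoichiometry, the first substitution should give the open-chain mono-ether acetate F3. A second exposure to the same catalyst at high dilution closes the ring and comes back to the route at 16, so that steps 6 and 8 are not needed.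

3. Step 1. What may go wrong: facial control in the coupling of two open-chain α-ester radicals may be low, giving all three diastereomeric diesters; bromine transfer from CuBr2 or simple re-protonation may compete. Fallback, cyclic stereocontrol through an acetal template: it sets out from 1. Saponification (LiOH, THF/H2O) gives (R)-3-hydroxybutanoic acid F4. Acetalisation with pivalaldehyde (TsOH, pentane, water removal) gives (2R,6R)-2-tert-butyl-6-methyl-1,3-dioxan-4-one F5. Enolisation (LiN(i-Pr)2, THF, −78 °C) and oxidative coupling of two molecules of the enolate with CuBr2 at −78 °C should give the 5,5'-linked bis-dioxanone F6, each new bond trans to the ring methyl. HCl/MeOH followed by TsOH in toluene removes the acetals, lactonises and comes back to the route at 4.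

**Further compounds**

F1 | step 10 | bis(titanacyclopentadiene) from 18, Ti(O-i-Pr)2 bridging C5/C8 and C5'/C8' | C[C@H]1O[C@H]2C3C(=C([Si](C)(C)C)[Ti](OC(C)C)(OC(C)C)C=3B4OC(C)(C)C(C)(C)O4)[C@@H]1[C@H]1C3C(=C(B4OC(C)(C)C(C)(C)O4)[Ti](OC(C)C)(OC(C)C)C=3[Si](C)(C)C)[C@@H]2O[C@@H]1C
F2 | step 10 | bis(aryltitanium) sulfinate of cage 21, titanium at C6/C6' | C[C@H]1O[C@H]2c3c(c([Si](C)(C)C)c([Ti](OC(C)C)(OC(C)C)OS(=O)c4ccc(C)cc4)cc3B4OC(C)(C)C(C)(C)O4)[C@@H]1[C@H]1c3c(c(B4OC(C)(C)C(C)(C)O4)cc([Ti](OC(C)C)(OC(C)C)OS(=O)c4ccc(C)cc4)c3[Si](C)(C)C)[C@@H]2O[C@@H]1C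
F3 | step 7 | open-chain mono-ether acetate, (S) at the new ether carbon, acetate-bearing carbon as epimer mixture | C[C@@H](O)[C@H](C#C[Si](C)(C)C)[C@@H](C#C[Si](C)(C)C)[C@@H](C)O[C@@H](C#C)C(OC(C)=O)C#C
F4 | step 1 | (R)-3-hydroxybutanoic acid | C[C@@H](O)CC(=O)O
F5 | step 1 | (2R,6R)-2-tert-butyl-6-methyl-1,3-dioxan-4-one | C[C@@H]1CC(=O)O[C@@H](O1)C(C)(C)C
F6 | step 1 | (2R,2'R,5R,5'R,6R,6'R)-2,2'-di-tert-butyl-6,6'-dimethyl-[5,5'-bi(1,3-dioxane)]-4,4'-dione | C[C@H]1O[C@@H](C(C)(C)C)OC(=O)[C@@H]1[C@H]1C(=O)O[C@H](C(C)(C)C)O[C@@H]1C
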